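## Analysis of the target

Compound 38 is a 7a-methyl-2,4,5,6,7,7a-hexahydro-1H-inden-2-one. A cyclopentenone (C1, C2, C3, C3a, C7a) is fused to a cyclohexane (C3a, C4, C5, C6, C7, C7a), and the enone C2(=O)–C3=C3a has its β-carbon at the ring fusion. The ring carries four stereocentres, C1 (R), C4 (S), C7 (R) and the quaternary C7a (S). The formylallyl chain at C1, the acyloxy group at C4, the carboxyl at C7 and the methyl at C7a all lie on one face. A fifth centre (R) sits in the (2E,4E)-4,6-dimethylocta-2,4-dienoyl residue and cannot be relayed from the ring. Because the enone ring is flat, C1 is equatorial and the methyl axial on the six-membered ring, so the C4 oxygen is axial (syn to the methyl across sp2 C3a) and the carboxyl equatorial. The sensitive groups are the 2-substituted acrolein, the γ-acyloxy enone, the epimerisable C1, and two esters of which only one may be cleaved. The hard part is the all-carbon quaternary C7a, flanked by the C7 stereocentre and by an sp2 carbon, together with three oxygen functions (C2, C4, side chain) that must be told apart. The strategy rests on C4: it is a secondary allylic carbinol bonded to the ring-fusion carbon C3a, so the C3a–C4 bond can be made by adding a cyclopentenyl metal at C3a to an aldehyde at the end of the C7–C6–C5 chain.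

## Retrosynthetic reasoning

**Unmasking (38 ⇒ 37 ⇒ 36 ⇒ 35).** The free acid and the acrolein tolerate the least further chemistry. They are carried as a tert-butyl ester and a silyl-protected allylic alcohol and released in the last three steps. The tert-butyl ester is chosen because it can be cleaved without touching the dienoate.

**C4–O acyl bond (35 ⇒ 27 + 33).** The ester is cut late because a dienoate would not survive the enolate chemistry at C1. The forward reaction must acylate a hindered axial allylic alcohol with retention. Acid 33 comes from 28 through 29, 31 and 32 by two olefinations; its stereocentre is bought.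

**C1–CH2 bond (26 ⇒ 25 ⇒ 20 + 23).** The side chain is attached by α′-alkylation of enone 20 with the symmetrical allyl bromide 23 (from 21 through 22). C1 is the only position with kinetically accessible acidic hydrogens. Its configuration is α to the ketone and is therefore left to equilibration (25 to 26).

**Oxidation state and protection (20 ⇒ 19 ⇒ 18 ⇒ 17).** The C2 ketone is drawn from a C2 silyl ether, so the enone appears with its alkene already at C3=C3a. C4 is held as a 4-methoxybenzyl ether, which is orthogonal to both silyl ethers and to the tert-butyl ester.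

**C3a–C4 bond (17 ⇒ 15), the key disconnection.** Cutting here removes the six-membered ring and the C4 stereocentre and leaves a cyclopentenyl iodide with an aldehyde on a three-carbon tether. The forward step (through alkenylchromium species 16) must form the ring bond at an sp2 carbon with retention, next to a quaternary centre, without disturbing the ester, the silyl ether or C7.

**Aldehyde (15 ⇒ 13 ⇒ 12).** The aldehyde is stored as a terminal alkene and the acid is esterified only after the C7–C7a bond is in place.

**C7–C7a bond (12 ⇒ 9 ⇒ 7 + 8).** The bond between the two adjacent stereocentres is cut as an ester-enolate [3,3] rearrangement of ester 9. It makes the quaternary centre by chirality transfer from the carbinol of 7 and sets C7 in the same event. It also leaves the alkenyl iodide at C3a and the allylic silyl ether at C2 exactly where the key step needs them. Two successive enolate alkylations were not chosen: they would need a resolution and would leave C7 to an acyclic ester enolate whose neighbour carries three groups of similar size.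

**Cyclopentenol (7 ⇒ 6 ⇒ 3 ⇒ 2 ⇒ 1).** The carbinol comes from 1,2-reduction of iodoenone 6, 6 from oxidative transposition of tertiary alcohol 3, and 3 from methyl addition to iodoenone 2, made from enone 1. The single stereocentre of 1 becomes C2. It is a spectator that relays chirality to the carbinol of 7 and then to C7a, and it is oxidised away in step 12. It keeps the tert-butyldimethylsilyl group that 1 already carries.

## Alternatives that were turned down

**Alternative 1:** The six-membered ring is closed with light. Irradiation near 350 nm would join C7a to C7 and C1 to the acetoxy-bearing carbon of a tethered enol acetate in one enone–alkene [2+2] event, giving the tricyclic acetoxycyclobutane A1. Loss of the acetate and retro-aldol opening of the cyclobutane would then leave a formyl group on C7.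
- For it: two bonds, two rings, the quaternary centre with its methyl in place and C7 are made in one step, and the fragmentation is dependable. In bonds per step it is stronger than the chosen route.
- Against it: a cyclobutane can only be cis-fused to the six-membered ring, so the future carboxyl carbon leaves the cycloaddition on the face of C1, trans to the C7a methyl. The target has it cis, so an epimerisation at C7 with no evident thermodynamic bias must follow.
- Against it: A1 has lost the C3=C3a alkene, which must be reintroduced towards a ring-fusion carbon; the formyl group must be oxidised; and a four-atom tether is the less favourable case for regiocontrol.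
- Comparison: the chosen route offers a thermal, suprafacial construction of C7a and C7 and keeps the C3=C3a alkene from the alkenyl iodide onwards.

**Alternative 2:** The angular methyl is made, not carried. The C7a–CH3 bond is traced back to a cyclopropane CH2 bridging C1 and C7a, installed by a hydroxyl-directed Simmons–Smith reaction (Et2Zn, CH2I2) on a C1=C7a alkene under control of the C2 allylic alcohol, giving cyclopropyl carbinol A2. After oxidation at C2, reductive opening of the C1–CH2 bond would reveal the methyl and a C1 enolate.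
- For it: directed cyclopropanation is one of the most predictable facial controls available, at least as secure as the chirality transfer used here, and the opening would give a regiodefined enolate for the allylation.
- Against it: it needs a bicyclic precursor with a tetrasubstituted C1=C7a alkene and the C4 and C7 centres already in place. A2 is saturated at C3a, so the enone alkene must be introduced afterwards. The cyclopropane may open at C1–C7a instead of C1–CH2. More redox steps are needed.
- Comparison: the chosen route is shorter to the enone and never has to desaturate towards C3a.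

**Alternative 3:** The five-membered ring is disconnected. A propargylic pivalate at C3 on a C3a=C7a cyclohexene would rearrange under (Ph3P)AuSbF6 (cationic monovalent gold) in wet acetonitrile, forming C1–C7a and delivering hydrindenone A3, the silyl analogue of enone 20.
- For it: on step economy it is stronger than the chosen route. The enone arrives in one step with the C2 ketone and the C3=C3a alkene in place, and steps 10 to 12 of the chosen route would fall away.
- Against it: the new bond is made at a fully substituted alkene carbon, and the configuration of C7a then rests on remote substituents at C4 and C7 or on chirality transfer to a tetrasubstituted terminus, neither of which is assured. The cis-1,4-disubstituted cyclohexene must first be made as a single enantiomer. A 1,3-acyloxy shift to an allene competes.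
- Comparison: the chosen route sets C7a by a sigmatropic shift from a chiral-pool carbinol and makes the ring bond at an sp2 carbon with retention, so C7a does not depend on facial selectivity at a tetrasubstituted alkene.

Key step: step 9

Assumption: enone 1, acid 8, diol 21 and acid 28 are taken as purchased, 1 and 28 as single enantiomers. TBS = tert-butyldimethylsilyl, PMB = 4-methoxybenzyl.

## Route

Step 1
Reactants: 1 (S)-4-(TBSO)cyclopent-2-en-1-one
Product: 2 (S)-4-(TBSO)-2-iodocyclopent-2-en-1-one
Conditions: I2, pyridine, CH2Cl2, 0 °C to rt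
Reagents that add atoms: iodine, II
Why: α-Iodination of an enone by pyridine addition, iodination of the enolate and elimination; the β-unsubstituted enone is the ideal substrate and its γ-stereocentre is not enolisable.

Step 2
Reactants: 2 iodoenone
Product: 3 (1R,4S)-4-(TBSO)-2-iodo-1-methylcyclopent-2-en-1-ol
Conditions: MeMgBr, CeCl3, THF, −78 °C
Reagents that add atoms: methylmagnesium bromide, C[Mg]Br
Why: 1,2-Addition of the organocerium reagent formed in the flask, which suppresses enolisation and loss of the silyloxy group and does not exchange with the alkenyl iodide. Attack anti to the silyloxy group should give mainly the 1R carbinol, a centre that is erased in step 3.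

Step 3
Reactants: 3 tertiary allylic alcohol
Product: 6 (S)-5-(TBSO)-2-iodo-3-methylcyclopent-2-en-1-one, via tertiary chlorochromate ester 4 (not isolated), via transposed chlorochromate ester 5 (not isolated)
Conditions: pyridinium chlorochromate (C5H5NH)[CrO3Cl], 4 Å molecular sieves, CH2Cl2, rt
Reagents that add atoms: none
Why: Oxidative 1,3-transposition of a tertiary allylic alcohol (Dauben–Babler): ester 4 undergoes a suprafacial [3,3] shift to 5, which is oxidised to the ketone. The carbonyl ends next to the silyloxy carbon and the methyl on the alkene carbon that becomes C7a; the non-basic medium protects the α-silyloxy centre from enolisation.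

Step 4
Reactants: 6 iodoenone
Product: 7 (1S,5S)-5-(TBSO)-2-iodo-3-methylcyclopent-2-en-1-ol
Conditions: NaBH4, CeCl3·7H2O, MeOH, −78 °C
Reagents that add atoms: none
Why: Luche 1,2-reduction; hydride is delivered anti to the neighbouring silyloxy group, so the new hydroxyl is cis to it (1S). The alkenyl iodide is not reduced and the ketone is removed before it can enolise.

Step 5
Reactants: 7 cis-iodocyclopentenol; 8 hex-5-enoic acid
Product: 9 (1S,5S)-5-(TBSO)-2-iodo-3-methylcyclopent-2-en-1-yl hex-5-enoate
Conditions: dicyclohexylcarbodiimide, 4-dimethylaminopyridine (cat.), CH2Cl2, 0 °C to rt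
Reagents that add atoms: none
Why: Steglich esterification of a secondary allylic alcohol with retention; the near-neutral conditions avoid silyl migration between the cis oxygens.

Step 6
Reactants: 9 allylic ester
Product: 12 (2R)-2-[(1S,4S)-4-(TBSO)-2-iodo-1-methylcyclopent-2-en-1-yl]hex-5-enoic acid, via (E)-silyl ketene acetal 10 (not isolated), via trimethylsilyl ester 11 (not isolated)
Conditions: LiN(iPr)2, THF, −78 °C; Me3SiCl, Et3N, −78 °C to 65 °C; then 0.5 M HCl, 0 °C
Reagents that add atoms: none
Why: Ireland–Claisen rearrangement, a reaction type established for 2-halocycloalkenyl esters. The [3,3] shift is suprafacial, so C7 bonds to C7a on the face that carried the ester oxygen and C7a is fixed as S by chirality transfer from the carbinol. The cis silyloxy group at C2 blocks the chair-like array, and the boat-like array should translate the E geometry of 10 (kinetic enolisation in THF) into R at C7.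

Step 7
Reactants: 12 carboxylic acid
Product: 13 tert-butyl (2R)-2-[(1S,4S)-4-(TBSO)-2-iodo-1-methylcyclopent-2-en-1-yl]hex-5-enoate
Conditions: tert-butyl 2,2,2-trichloroacetimidate, cyclohexane/CH2Cl2, rt
Reagents that add atoms: tert-butyl 2,2,2-trichloroacetimidate, CC(C)(C)OC(=N)C(Cl)(Cl)Cl
Why: tert-Butylation through a tert-butyl cation–carboxylate ion pair is insensitive to the congestion around C7, and no strong acid is present that would remove the silyl ether.

Step 8
Reactants: 13 tert-butyl hexenoate
Product: 15 tert-butyl (2R)-2-[(1S,4S)-4-(TBSO)-2-iodo-1-methylcyclopent-2-en-1-yl]-5-oxopentanoate, via vicinal diol 14 (not isolated)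
Conditions: OsO4 (cat.), NaIO4, 2,6-lutidine, dioxane/H2O, rt
Reagents that add atoms: sodium periodate (terminal oxygen source), [Na+].[O-]I(=O)(=O)=O; osmium tetroxide (catalytic oxygen carrier), O=[Os](=O)(=O)=O
Why: Lemieux–Johnson cleavage; OsO4 dihydroxylates the monosubstituted terminal alkene far faster than the hindered, electron-poor iodoalkene, and periodate cleaves diol 14 to the aldehyde.

Step 9
Reactants: 15 iodo aldehyde
Product: 17 tert-butyl (2S,4S,7R,7aS)-2-(TBSO)-4-hydroxy-7a-methyl-2,4,5,6,7,7a-hexahydro-1H-indene-7-carboxylate, via alkenylchromium dichloride 16 (not isolated)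
Conditions: CrCl2 (8 equiv), NiCl2 (2 mol %), degassed DMF, 0.01 M, rt
Reagents that add atoms: none
Why: NiCl2 is reduced by CrCl2 to zerovalent nickel, which inserts into the C3a–I bond; transmetalation to trivalent chromium gives 16 and divalent chromium returns the nickel to its cycle. The aldehyde binds to the oxophilic chromium and the alkenyl group migrates to the carbonyl carbon with retention at C3a, forming C3a–C4 in a 6-exo-trig closure of the six-membered ring; the closest known reaction is the intramolecular Nozaki–Hiyama–Kishi coupling of cycloalkenyl iodides or triflates with tethered aldehydes. The new centre C4 is controlled by the tether: C7 lies on the face of the cyclopentene opposite the C7a methyl, so the aldehyde carbon reaches C3a from that face while its oxygen stays on the chromium in the ring plane. When C4 swings into that plane the C–O bond is left axial on the methyl face, which is the 4S carbinol. In this chair-like array the tert-butyl ester is equatorial and the methyl axial, so nothing else opposes the closure. The competing in-plane delivery with the oxygen equatorial would give the C4 epimer; this facial selectivity is what the step needs and is its least certain point. Chemoselectivity is secured by the reagent: alkenylchromium species add to aldehydes but not to esters, do not epimerise C7 or enolise the aldehyde, and tolerate the silyl ether. The quaternary neighbour does not hinder insertion at an sp2 carbon, and the dilution disfavours intermolecular addition.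

Step 10
Reactants: 17 bicyclic allylic alcohol
Product: 18 tert-butyl (2S,4S,7R,7aS)-2-(TBSO)-4-(PMBO)-7a-methyl-2,4,5,6,7,7a-hexahydro-1H-indene-7-carboxylate
Conditions: NaH, 4-methoxybenzyl chloride, Bu4NI (cat.), DMF, 0 °C to rt
Reagents that add atoms: 4-methoxybenzyl chloride, COc1ccc(CCl)cc1
Why: Williamson etherification of the alkoxide with the benzylic iodide formed in the flask; the ether is orthogonal to both silyl ethers and to the tert-butyl ester, which is too hindered to be attacked or enolised.

Step 11
Reactants: 18 silyl ether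
Product: 19 tert-butyl (2S,4S,7R,7aS)-2-hydroxy-4-(PMBO)-7a-methyl-2,4,5,6,7,7a-hexahydro-1H-indene-7-carboxylate
Conditions: Bu4NF, THF, rt
Reagents that add atoms: none
Why: Fluoride cleaves the only silyl ether; no base-sensitive group is present at this stage.

Step 12
Reactants: 19 C2 allylic alcohol
Product: 20 tert-butyl (4S,7R,7aS)-4-(PMBO)-7a-methyl-2-oxo-2,4,5,6,7,7a-hexahydro-1H-indene-7-carboxylate
Conditions: Dess–Martin periodinane, CH2Cl2, rt
Reagents that add atoms: none
Why: Oxidation of the allylic alcohol gives the enone with its alkene already at C3=C3a; C4 is an ether and cannot be oxidised.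

Step 13
Reactants: 21 2-methylidenepropane-1,3-diol
Product: 22 2-[(TBSO)methyl]prop-2-en-1-ol
Conditions: NaH (1.0 equiv), THF, 0 °C; tert-butyldimethylsilyl chloride, rt
Reagents that add atoms: tert-butyldimethylsilyl chloride, CC(C)(C)[Si](C)(C)Cl
Why: Monosilylation through the sparingly soluble monosodium alkoxide of the symmetrical diol.

Step 14
Reactants: 22 monosilylated diol
Product: 23 {[2-(bromomethyl)prop-2-en-1-yl]oxy}(tert-butyl)dimethylsilane
Conditions: CBr4, PPh3, CH2Cl2, 0 °C
Reagents that add atoms: carbon tetrabromide, BrC(Br)(Br)Br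
Why: Appel bromination of a primary allylic alcohol under neutral conditions; the allyl unit is symmetrical, so direct and allylic displacement give the same product.

Step 15
Reactants: 20 enone; 23 allylic bromide
Product: 25 tert-butyl (1S,4S,7R,7aS)-1-{2-[(TBSO)methyl]prop-2-en-1-yl}-4-(PMBO)-7a-methyl-2-oxo-2,4,5,6,7,7a-hexahydro-1H-indene-7-carboxylate, via lithium enolate 24 (not isolated)
Conditions: LiN(iPr)2, THF, −78 °C; 23, DMPU, −78 to −30 °C
Reagents that add atoms: none
Why: Kinetic α′-deprotonation gives cross-conjugated enolate 24; the γ-hydrogen at C4 is equatorial and lies in the nodal plane of the π system, and the C7 hydrogen is far less acidic. C-Alkylation from the face away from the C7a methyl should give mainly the 1S epimer.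

Step 16
Reactants: 25 C1-alkylated enone (1S)
Product: 26 tert-butyl (1R,4S,7R,7aS)-1-{2-[(TBSO)methyl]prop-2-en-1-yl}-4-(PMBO)-7a-methyl-2-oxo-2,4,5,6,7,7a-hexahydro-1H-indene-7-carboxylate
Conditions: DBU (0.3 equiv), CH2Cl2, rt
Reagents that add atoms: none
Why: Base-mediated equilibration at C1 through the enolate: with the side chain cis to the C7a methyl it is anti to the C7a–C7 bond and clear of the C7 substituents, so the 1R epimer should be favoured. C4 is not deprotonated for the stereoelectronic reason given in step 15.

Step 17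
Reactants: 26 PMB ether (1R)
Product: 27 tert-butyl (1R,4S,7R,7aS)-1-{2-[(TBSO)methyl]prop-2-en-1-yl}-4-hydroxy-7a-methyl-2-oxo-2,4,5,6,7,7a-hexahydro-1H-indene-7-carboxylate
Conditions: DDQ, CH2Cl2/pH 7 buffer, 0 °C to rt
Reagents that add atoms: none
Why: Oxidative cleavage of the 4-methoxybenzyl ether under neutral conditions leaves the silyl ether, the tert-butyl ester and the C1 centre untouched.

Step 18
Reactants: 28 (R)-2-methylbutanoic acid
Product: 29 (R)-2-methylbutan-1-ol
Conditions: LiAlH4, Et2O, 0 °C to rt
Reagents that add atoms: none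
Why: Hydride reduction of the acid through its carboxylate, which is not enolised, so the stereocentre is kept.

Step 19
Reactants: 29 (R)-2-methylbutan-1-ol
Product: 31 (2E,4R)-2,4-dimethylhex-2-enal, via (R)-2-methylbutanal 30 (not isolated)
Conditions: Dess–Martin periodinane, CH2Cl2, 0 °C to rt; then Ph3P=C(CH3)CHO, toluene, 80 °C
Reagents that add atoms: 2-(triphenylphosphoranylidene)propanal, CC(C=O)=P(c1ccccc1)(c1ccccc1)c1ccccc1
Why: Oxidation to aldehyde 30 and Wittig olefination without isolation limit racemisation of the α-branched aldehyde; the stabilised formyl ylide gives the E trisubstituted enal.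

Step 20
Reactants: 31 enal
Product: 32 ethyl (2E,4E,6R)-4,6-dimethylocta-2,4-dienoate
Conditions: triethyl phosphonoacetate, NaH, THF, 0 °C to rt
Reagents that add atoms: triethyl phosphonoacetate, CCOC(=O)CP(=O)(OCC)OCC
Why: Horner–Wadsworth–Emmons olefination, E-selective for the new disubstituted alkene.

Step 21
Reactants: 32 ethyl dienoate
Product: 33 (2E,4E,6R)-4,6-dimethylocta-2,4-dienoic acid
Conditions: LiOH, THF/MeOH/H2O, rt; then 1 M HCl
Reagents that add atoms: lithium hydroxide, [Li+].[OH-]
Why: Saponification of the ethyl ester; the stereocentre is remote from the carboxyl and is not at risk.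

Step 22
Reactants: 27 C4 alcohol; 33 dienoic acid
Product: 35 tert-butyl (1R,4S,7R,7aS)-1-{2-[(TBSO)methyl]prop-2-en-1-yl}-4-{[(2E,4E,6R)-4,6-dimethylocta-2,4-dienoyl]oxy}-7a-methyl-2-oxo-2,4,5,6,7,7a-hexahydro-1H-indene-7-carboxylate, via mixed anhydride 34 (not isolated)
Conditions: 2,4,6-trichlorobenzoyl chloride, Et3N, toluene, rt; then 27, 4-dimethylaminopyridine, toluene, rt to 40 °C
Reagents that add atoms: none
Why: Yamaguchi esterification through mixed anhydride 34 acylates the hindered axial alcohol with retention at C4. The acid has no hydrogen on its γ-carbon, so a vinylketene and deconjugation of the diene are excluded.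

Step 23
Reactants: 35 silyl ether
Product: 36 tert-butyl (1R,4S,7R,7aS)-4-{[(2E,4E,6R)-4,6-dimethylocta-2,4-dienoyl]oxy}-1-[2-(hydroxymethyl)prop-2-en-1-yl]-7a-methyl-2-oxo-2,4,5,6,7,7a-hexahydro-1H-indene-7-carboxylate
Conditions: HF·pyridine, pyridine, THF, 0 °C to rt
Reagents that add atoms: none
Why: Buffered HF·pyridine removes the primary allylic silyl ether; both esters, the enone and C1 are stable in the mildly acidic medium.

Step 24
Reactants: 36 allylic alcohol
Product: 37 tert-butyl (1R,4S,7R,7aS)-4-{[(2E,4E,6R)-4,6-dimethylocta-2,4-dienoyl]oxy}-1-(2-formylprop-2-en-1-yl)-7a-methyl-2-oxo-2,4,5,6,7,7a-hexahydro-1H-indene-7-carboxylate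
Conditions: MnO2, CH2Cl2, rt
Reagents that add atoms: none
Why: MnO2 oxidises the primary allylic alcohol selectively to the 2-substituted acrolein; no other hydroxyl is present.

Step 25
Reactants: 37 tert-butyl ester
Product: 38 (1R,4S,7R,7aS)-4-{[(2E,4E,6R)-4,6-dimethylocta-2,4-dienoyl]oxy}-1-(2-formylprop-2-en-1-yl)-7a-methyl-2-oxo-2,4,5,6,7,7a-hexahydro-1H-indene-7-carboxylic acid
Conditions: CF3CO2H, CH2Cl2, 0 °C
Reagents that add atoms: none
Why: Acidolysis of the tert-butyl ester with loss of 2-methylpropene. The allylic C4 ester should not ionise, because the cation would be conjugated with the electron-poor enone, and the dienoate and the enal tolerate a short exposure at 0 °C.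

## Compound list

1 | (S)-4-(TBSO)cyclopent-2-en-1-one | O=C1C=C[C@@H](O[Si](C)(C)C(C)(C)C)C1 | starting material
2 | (S)-4-(TBSO)-2-iodocyclopent-2-en-1-one | O=C1C(I)=C[C@@H](O[Si](C)(C)C(C)(C)C)C1 | intermediate
3 | (1R,4S)-4-(TBSO)-2-iodo-1-methylcyclopent-2-en-1-ol | C[C@]1(O)C(I)=C[C@@H](O[Si](C)(C)C(C)(C)C)C1 | intermediate
4 | tertiary chlorochromate ester of 3 | C[C@]1(O[Cr](=O)(=O)Cl)C(I)=C[C@@H](O[Si](C)(C)C(C)(C)C)C1 | intermediate
5 | transposed chlorochromate ester, (1S,5S)-5-(TBSO)-2-iodo-3-methylcyclopent-2-en-1-yl chlorochromate | Cl[Cr](=O)(=O)O[C@@H]1C(I)=C(C)C[C@@H]1O[Si](C)(C)C(C)(C)C | intermediate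
6 | (S)-5-(TBSO)-2-iodo-3-methylcyclopent-2-en-1-one | CC1=C(I)C(=O)[C@@H](O[Si](C)(C)C(C)(C)C)C1 | intermediate
7 | (1S,5S)-5-(TBSO)-2-iodo-3-methylcyclopent-2-en-1-ol | O[C@@H]1C(I)=C(C)C[C@@H]1O[Si](C)(C)C(C)(C)C | intermediate
8 | hex-5-enoic acid | C=CCCCC(=O)O | starting material
9 | (1S,5S)-5-(TBSO)-2-iodo-3-methylcyclopent-2-en-1-yl hex-5-enoate | C=CCCCC(=O)O[C@@H]1C(I)=C(C)C[C@@H]1O[Si](C)(C)C(C)(C)C | intermediate
10 | (E)-trimethylsilyl ketene acetal of 9 | C=CCC/C=C(/O[Si](C)(C)C)O[C@@H]1C(I)=C(C)C[C@@H]1O[Si](C)(C)C(C)(C)C | intermediate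
11 | trimethylsilyl ester of 12 | IC1=C[C@@H](O[Si](C)(C)C(C)(C)C)C[C@@]1(C)[C@H](C(=O)O[Si](C)(C)C)CCC=C | intermediate
12 | (2R)-2-[(1S,4S)-4-(TBSO)-2-iodo-1-methylcyclopent-2-en-1-yl]hex-5-enoic acid | IC1=C[C@@H](O[Si](C)(C)C(C)(C)C)C[C@@]1(C)[C@H](C(=O)O)CCC=C | intermediate
13 | tert-butyl (2R)-2-[(1S,4S)-4-(TBSO)-2-iodo-1-methylcyclopent-2-en-1-yl]hex-5-enoate | IC1=C[C@@H](O[Si](C)(C)C(C)(C)C)C[C@@]1(C)[C@H](C(=O)OC(C)(C)C)CCC=C | intermediate
14 | tert-butyl (2R)-2-[(1S,4S)-4-(TBSO)-2-iodo-1-methylcyclopent-2-en-1-yl]-5,6-dihydroxyhexanoate (both C5 epimers) | IC1=C[C@@H](O[Si](C)(C)C(C)(C)C)C[C@@]1(C)[C@H](C(=O)OC(C)(C)C)CCC(O)CO | intermediate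
15 | tert-butyl (2R)-2-[(1S,4S)-4-(TBSO)-2-iodo-1-methylcyclopent-2-en-1-yl]-5-oxopentanoate | IC1=C[C@@H](O[Si](C)(C)C(C)(C)C)C[C@@]1(C)[C@H](C(=O)OC(C)(C)C)CCC=O | intermediate
16 | alkenylchromium dichloride from 15 (chromium in place of iodine) | Cl[Cr](Cl)C1=C[C@@H](O[Si](C)(C)C(C)(C)C)C[C@@]1(C)[C@H](C(=O)OC(C)(C)C)CCC=O | intermediate
17 | tert-butyl (2S,4S,7R,7aS)-2-(TBSO)-4-hydroxy-7a-methyl-2,4,5,6,7,7a-hexahydro-1H-indene-7-carboxylate | C1[C@H](O[Si](C)(C)C(C)(C)C)C=C2[C@@H](O)CC[C@@H](C(=O)OC(C)(C)C)[C@@]21C | intermediate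
18 | tert-butyl (2S,4S,7R,7aS)-2-(TBSO)-4-(PMBO)-7a-methyl-2,4,5,6,7,7a-hexahydro-1H-indene-7-carboxylate | C1[C@H](O[Si](C)(C)C(C)(C)C)C=C2[C@@H](OCc3ccc(OC)cc3)CC[C@@H](C(=O)OC(C)(C)C)[C@@]21C | intermediate
19 | tert-butyl (2S,4S,7R,7aS)-2-hydroxy-4-(PMBO)-7a-methyl-2,4,5,6,7,7a-hexahydro-1H-indene-7-carboxylate | C1[C@H](O)C=C2[C@@H](OCc3ccc(OC)cc3)CC[C@@H](C(=O)OC(C)(C)C)[C@@]21C | intermediate
20 | tert-butyl (4S,7R,7aS)-4-(PMBO)-7a-methyl-2-oxo-2,4,5,6,7,7a-hexahydro-1H-indene-7-carboxylate | C1C(=O)C=C2[C@@H](OCc3ccc(OC)cc3)CC[C@@H](C(=O)OC(C)(C)C)[C@@]21C | intermediate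
21 | 2-methylidenepropane-1,3-diol | C=C(CO)CO | starting material
22 | 2-[(TBSO)methyl]prop-2-en-1-ol | C=C(CO)CO[Si](C)(C)C(C)(C)C | intermediate
23 | {[2-(bromomethyl)prop-2-en-1-yl]oxy}(tert-butyl)dimethylsilane | C=C(CBr)CO[Si](C)(C)C(C)(C)C | intermediate
24 | lithium enolate of 20 (C1=C2–OLi) | C1=C(O[Li])C=C2[C@@H](OCc3ccc(OC)cc3)CC[C@@H](C(=O)OC(C)(C)C)[C@@]21C | intermediate
25 | tert-butyl (1S,4S,7R,7aS)-1-{2-[(TBSO)methyl]prop-2-en-1-yl}-4-(PMBO)-7a-methyl-2-oxo-2,4,5,6,7,7a-hexahydro-1H-indene-7-carboxylate | C=C(CO[Si](C)(C)C(C)(C)C)C[C@@H]1C(=O)C=C2[C@@H](OCc3ccc(OC)cc3)CC[C@@H](C(=O)OC(C)(C)C)[C@@]21C | intermediate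
26 | tert-butyl (1R,4S,7R,7aS)-1-{2-[(TBSO)methyl]prop-2-en-1-yl}-4-(PMBO)-7a-methyl-2-oxo-2,4,5,6,7,7a-hexahydro-1H-indene-7-carboxylate | C=C(CO[Si](C)(C)C(C)(C)C)C[C@H]1C(=O)C=C2[C@@H](OCc3ccc(OC)cc3)CC[C@@H](C(=O)OC(C)(C)C)[C@@]21C | intermediate
27 | tert-butyl (1R,4S,7R,7aS)-1-{2-[(TBSO)methyl]prop-2-en-1-yl}-4-hydroxy-7a-methyl-2-oxo-2,4,5,6,7,7a-hexahydro-1H-indene-7-carboxylate | C=C(CO[Si](C)(C)C(C)(C)C)C[C@H]1C(=O)C=C2[C@@H](O)CC[C@@H](C(=O)OC(C)(C)C)[C@@]21C | intermediate
28 | (R)-2-methylbutanoic acid | CC[C@@H](C)C(=O)O | starting material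
29 | (R)-2-methylbutan-1-ol | CC[C@@H](C)CO | intermediate
30 | (R)-2-methylbutanal | CC[C@@H](C)C=O | intermediate
31 | (2E,4R)-2,4-dimethylhex-2-enal | O=C/C(C)=C/[C@H](C)CC | intermediate
32 | ethyl (2E,4E,6R)-4,6-dimethylocta-2,4-dienoate | CCOC(=O)/C=C/C(C)=C/[C@H](C)CC | intermediate
33 | (2E,4E,6R)-4,6-dimethylocta-2,4-dienoic acid | OC(=O)/C=C/C(C)=C/[C@H](C)CC | intermediate
34 | mixed anhydride of 33 with 2,4,6-trichlorobenzoic acid | O=C(/C=C/C(C)=C/[C@H](C)CC)OC(=O)c1c(Cl)cc(Cl)cc1Cl | intermediate
35 | tert-butyl (1R,4S,7R,7aS)-1-{2-[(TBSO)methyl]prop-2-en-1-yl}-4-{[(2E,4E,6R)-4,6-dimethylocta-2,4-dienoyl]oxy}-7a-methyl-2-oxo-2,4,5,6,7,7a-hexahydro-1H-indene-7-carboxylate | C=C(CO[Si](C)(C)C(C)(C)C)C[C@H]1C(=O)C=C2[C@@H](OC(=O)/C=C/C(C)=C/[C@H](C)CC)CC[C@@H](C(=O)OC(C)(C)C)[C@@]21C | intermediate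
36 | tert-butyl (1R,4S,7R,7aS)-4-{[(2E,4E,6R)-4,6-dimethylocta-2,4-dienoyl]oxy}-1-[2-(hydroxymethyl)prop-2-en-1-yl]-7a-methyl-2-oxo-2,4,5,6,7,7a-hexahydro-1H-indene-7-carboxylate | C=C(CO)C[C@H]1C(=O)C=C2[C@@H](OC(=O)/C=C/C(C)=C/[C@H](C)CC)CC[C@@H](C(=O)OC(C)(C)C)[C@@]21C | intermediate
37 | tert-butyl (1R,4S,7R,7aS)-4-{[(2E,4E,6R)-4,6-dimethylocta-2,4-dienoyl]oxy}-1-(2-formylprop-2-en-1-yl)-7a-methyl-2-oxo-2,4,5,6,7,7a-hexahydro-1H-indene-7-carboxylate | C=C(C=O)C[C@H]1C(=O)C=C2[C@@H](OC(=O)/C=C/C(C)=C/[C@H](C)CC)CC[C@@H](C(=O)OC(C)(C)C)[C@@]21C | intermediate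
38 | (1R,4S,7R,7aS)-4-{[(2E,4E,6R)-4,6-dimethylocta-2,4-dienoyl]oxy}-1-(2-formylprop-2-en-1-yl)-7a-methyl-2-oxo-2,4,5,6,7,7a-hexahydro-1H-indene-7-carboxylic acid | C=C(C=O)C[C@H]1C(=O)C=C2[C@@H](OC(=O)/C=C/C(C)=C/[C@H](C)CC)CC[C@@H](C(=O)O)[C@@]21C | target

## Step count and risks

Total: 25 steps. Longest linear sequence: 19 steps from enone 1 (steps 1 to 12, 15 to 17 and 22 to 25). Side branches: steps 13 and 14 (bromide 23) and steps 18 to 21 (acid 33).

**Step 9 (key step).** The likely failure is poor facial selectivity at the aldehyde, because an in-plane delivery with the chromium-bound oxygen equatorial competes with delivery from the C7 face. Protonation of the alkenylchromium species before it reaches the aldehyde is a second risk.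

**Step 3.** The [3,3] shift may be slow across the iodine-bearing, electron-poor alkene, so that ionisation and elimination of the tertiary allylic alcohol take over. The α-silyloxy ketone product may also enolise, which would erode the enantiomeric purity of everything that follows. The fallback changes the order of events and sets out from enone 1. MeMgBr/CeCl3 gives (1R,4S)-4-(TBSO)-1-methylcyclopent-2-en-1-ol F1, whose oxidative transposition now runs across an electron-rich alkene to (S)-5-(TBSO)-3-methylcyclopent-2-en-1-one F2. α-Iodination (I2, pyridine, CH2Cl2, 0 °C) comes back at 6.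

**Step 6.** Partition between boat-like and chair-like arrays, or incomplete E selectivity in the enolisation, would give a mixture at C7; C7a is not at risk. The fallback sets C7 after ring closure instead of in the rearrangement. It sets out from ester 9, which is rearranged as before. The C7 epimer (2S)-2-[(1S,4S)-4-(TBSO)-2-iodo-1-methylcyclopent-2-en-1-yl]hex-5-enoic acid F3 is carried through steps 7 to 9 as the tert-butyl ester F4, the aldehyde F5 and the bicyclic alcohol F6 (drawn with C4 as in 17). F6 is deprotonated at oxygen and at C7 with an excess of LiN(iPr)2 (THF, −78 to −20 °C), and the ester enolate is protonated at −78 °C with 2,6-di-tert-butylphenol from the face opposite the axial C7a methyl. This places the ester equatorial and comes back at 17.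

**Step 16.** The equilibrium may not favour the 1R epimer strongly enough, or slow base-induced loss of 4-methoxybenzyl alcohol from the γ-position may compete. The fallback uses kinetic control and sets out from 25. LiN(SiMe3)2 (THF, −78 °C) regenerates the enolate as the lithium enolate of 25 F7, which is protonated at −78 °C with 2,6-di-tert-butylphenol on the face away from the C7a methyl and comes back at 26.

**Step 25.** Acid-induced ionisation of the allylic C4 ester, or oligomerisation of the acrolein during acidolysis and concentration, may occur. The fallback reverses the last two operations so that the enal never meets acid. It sets out from alcohol 36: CF3CO2H in CH2Cl2 at 0 °C gives the hydroxy acid (1R,4S,7R,7aS)-4-{[(2E,4E,6R)-4,6-dimethylocta-2,4-dienoyl]oxy}-1-[2-(hydroxymethyl)prop-2-en-1-yl]-7a-methyl-2-oxo-2,4,5,6,7,7a-hexahydro-1H-indene-7-carboxylic acid F8, and oxidation of its allylic alcohol with MnO2 in CH2Cl2 comes back at target 38.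

## Further compounds

F1 | step 3 | (1R,4S)-4-(TBSO)-1-methylcyclopent-2-en-1-ol | C[C@]1(O)C=C[C@@H](O[Si](C)(C)C(C)(C)C)C1
F2 | step 3 | (S)-5-(TBSO)-3-methylcyclopent-2-en-1-one | CC1=CC(=O)[C@@H](O[Si](C)(C)C(C)(C)C)C1
F3 | step 6 | (2S)-2-[(1S,4S)-4-(TBSO)-2-iodo-1-methylcyclopent-2-en-1-yl]hex-5-enoic acid | IC1=C[C@@H](O[Si](C)(C)C(C)(C)C)C[C@@]1(C)[C@@H](C(=O)O)CCC=C
F4 | step 6 | tert-butyl (2S)-2-[(1S,4S)-4-(TBSO)-2-iodo-1-methylcyclopent-2-en-1-yl]hex-5-enoate | IC1=C[C@@H](O[Si](C)(C)C(C)(C)C)C[C@@]1(C)[C@@H](C(=O)OC(C)(C)C)CCC=C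
F5 | step 6 | tert-butyl (2S)-2-[(1S,4S)-4-(TBSO)-2-iodo-1-methylcyclopent-2-en-1-yl]-5-oxopentanoate | IC1=C[C@@H](O[Si](C)(C)C(C)(C)C)C[C@@]1(C)[C@@H](C(=O)OC(C)(C)C)CCC=O
F6 | step 6 | tert-butyl (2S,4S,7S,7aS)-2-(TBSO)-4-hydroxy-7a-methyl-2,4,5,6,7,7a-hexahydro-1H-indene-7-carboxylate | C1[C@H](O[Si](C)(C)C(C)(C)C)C=C2[C@@H](O)CC[C@H](C(=O)OC(C)(C)C)[C@@]21C
F7 | step 16 | lithium enolate of 25 (C1=C2–OLi) | C=C(CO[Si](C)(C)C(C)(C)C)CC1=C(O[Li])C=C2[C@@H](OCc3ccc(OC)cc3)CC[C@@H](C(=O)OC(C)(C)C)[C@@]21C
F8 | step 25 | (1R,4S,7R,7aS)-4-{[(2E,4E,6R)-4,6-dimethylocta-2,4-dienoyl]oxy}-1-[2-(hydroxymethyl)prop-2-en-1-yl]-7a-methyl-2-oxo-2,4,5,6,7,7a-hexahydro-1H-indene-7-carboxylic acid | C=C(CO)C[C@H]1C(=O)C=C2[C@@H](OC(=O)/C=C/C(C)=C/[C@H](C)CC)CC[C@@H](C(=O)O)[C@@]21C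
A1 | alternative 1 | tricyclic acetoxycyclobutane photoadduct | O=C1C[C@@H]2[C@@H](O[Si](C)(C)C(C)(C)C)CC[C@@H]3[C@@H](OC(C)=O)[C@H]1[C@]23C
A2 | alternative 2 | cyclopropyl carbinol with a CH2 bridge between C1 and C7a | O[C@H]1C[C@@H]2[C@@H](O[Si](C)(C)C(C)(C)C)CC[C@@H](C(=O)OC(C)(C)C)[C@@]23C[C@@H]13
A3 | alternative 3 | tert-butyl (4S,7R,7aS)-4-(TBSO)-7a-methyl-2-oxo-2,4,5,6,7,7a-hexahydro-1H-indene-7-carboxylate | C1C(=O)C=C2[C@@H](O[Si](C)(C)C(C)(C)C)CC[C@@H](C(=O)OC(C)(C)C)[C@@]21C
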